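The runs were generated by integration with constants of no real substance; scatter was added.

Friday's last reading leaves 18.4% of the charge as neither target nor uncatalysed product, and beside that leftover the uncatalysed product still climbs, from 6.0% to 9.4%.

| flask | starting material | second substrate | free catalyst | temperature | remark | time |
|---|---|---|---|---|---|---|
| Monday's | 0.085 M | 0.085 M | 20 mM | 5 °C | run made earlier |  |
| Friday's | 0.13 M | 0.085 M | 20 mM | 16 °C | run made earlier |  |
| cedar | 0.17 M | 0.0850 M | 20 mM | 20 °C |  | 1.0 h |
| larch | 0.17 M | 0.0850 M | 20 mM | 0 °C |  | 1.0 h |

| run | time / min | target / % | uncatalysed product / % |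
|---|---|---|---|
| Monday's | 12.0 | 22.9 | 0.5 |
| Monday's | 30.0 | 50.0 | 2.4 |
| Monday's | 60.0 | 72.4 | 4.7 |
| Monday's | 120 | 82.2 | 4.0 |
| Friday's | 4.00 | 20.9 | 1.4 |
| Friday's | 8.00 | 36.5 | 3.0 |
| Friday's | 20.0 | 61.9 | 6.0 |
| Friday's | 50.0 | 72.2 | 9.4 |

(readings scatter by 0.5 percentage points)

- which flask leads in share of target in all that became target or uncatalysed product ("all alike" within 1.5 percentage points) (cedar / larch / all alike)
- share of target in all that became target or uncatalysed product, cedar
- share of target in all that became target or uncatalysed product, larch

Treat uncatalysed product as a first-order leak from that leftover, all that is neither target nor uncatalysed product. An early reading then gives the leak constant: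

leak constant = uncatalysed product / (time × average share left)

Using the average of the start and the reading, Monday's reading at 30.0 min gives 0.00108 /min, and Friday's at 8.00 min gives 0.00467 /min. Both carry the scatter of the readings. I assume a steady factor per degree between them and carry it on to each flask.

Now fold constant and time into one number, the leak number: leak constant × time, which counts how far the leak gets in the time given. For cedar it is 0.477, and for larch 0.0335. I let the lost share, which is one minus the selectivity, scale with it from the nearest run:

Friday's at 50.0 min: lost 11.5%, leak number 0.234
Monday's at 60.0 min: lost 6.10%, leak number 0.0650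
cedar: target share 76.5%
larch: target share 96.9%

Does one number suffice? Lost share per leak number is 0.937 on Monday and 0.493 on Friday, so Monday's is about twice Friday's. Cedar's number stands far above larch's, which gives my order of the flasks, but the two runs give no common scale, so I take the nearest run for each flask.

The forecast gave cedar 85.5%, above my figure, and larch 94%, with larch leading, on the ground that “Colder favours the target”.

The flasks give 79.1% for cedar and 95.6% for larch, so larch leads, with these steps running:

    catalyst intermediate A ⇌ free catalyst + target (K = 0.250 M, k = 3.60 /min, Ea = 77.0 kJ/mol, ΔH = −7.00 kJ/mol)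
    starting material → uncatalysed product (k = 0.0100 /min, Ea = 95.0 kJ/mol)
    starting material + free catalyst ⇌ catalyst intermediate A (K = 14.0 /M, k = 9.50 /M/min, Ea = 59.0 kJ/mol, ΔH = −48.0 kJ/mol)
    catalyst intermediate B → free catalyst + second product (k = 1.80 /min, Ea = 90.0 kJ/mol)
    second substrate + free catalyst ⇌ catalyst intermediate B (K = 7.70 /M, k = 20.0 /M/min, Ea = 51.0 kJ/mol, ΔH = −24.0 kJ/mol)
    (constants at 20 °C)

Between 0.500 h and 1.00 h cedar's target falls from 66.0% to 63.0%, while its uncatalysed product rises from 11.4% to 16.7%. Now scale from Friday's as for cedar's 0.477, this time for larch run at 15 °C. Its leak number is 0.245, which puts its target share at 87.9%, and that flask gave 88.4%.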